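The plan rests on ring B, the hexasubstituted benzene ring. Its phenol oxygen (on the carbon beside the lactone-carbonyl-bearing carbon) and its diaryl ether oxygen (on the carbon beside the lactol-bearing carbon) are para to each other, and the two ring carbons between them are shared with the five-membered lactol–lactone ring D. This is the hydroquinone that ring expansion of a 4-hydroxycyclobutenone carrying a butenolid-4-yl group on C4 gives.
The last disconnection to be made good is hydrogenolysis of the ring A benzyl ether and of the (S)-1-phenylethyl acetal at the lactol carbon. Before it, seven-membered ring C is cut at its ester C–O bond (lactonisation) and at its diaryl ether C–O bond (SNAr of the ring B C4 phenoxide on ring A fluoride 24).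
The ring B formyl group is cut next (ortho-formylation of the only free ring B carbon, directly after the ring expansion).
Ring B is cut at the bond between the phenol carbon and the lactone-bearing carbon, which is 4π opening and 6π closure of cyclobutenone 11. Compound 11 comes from allyl semisquarate 4 and 3-lithiofuran, the furan being turned into the butenolide acetal with singlet oxygen and (S)-1-phenylethanol.
Rings form in the order D (step 4), B (step 6), C (ether in step 13, ester in step 15); ring A is bought as 3-fluoro-5-methylphenol.

Key step: step 6

Assumption: the lactol carbon C1 of ring D is a 3-hydroxyphthalide carbon that can epimerise through the ring-opened formyl acid, so its S configuration is carried as a separable acetal up to the last step, is released there under neutral conditions without breaking a bond at C1, and the target is to be kept cold and away from acid, base and protic solvents.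

Step 1
Reactants: 1 squaric acid (3,4-dihydroxycyclobut-3-ene-1,2-dione)
Product: 2 diallyl squarate (3,4-bis(allyloxy)cyclobut-3-ene-1,2-dione)
Conditions: allyl alcohol (excess), toluene, Dean–Stark trap, reflux
Reagents that add atoms: allyl alcohol, C=CCO
Why: Squaric acid is a strong vinylogous acid that catalyses its own Fischer-type esterification once water is removed azeotropically, and allyl is chosen as the oxygen mask because zerovalent palladium can remove it later without the acid that would ionise the 1-phenylethyl acetal.

Step 2
Reactants: 2 diallyl squarate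
Product: 4 allyl semisquarate (3-(allyloxy)cyclobut-3-ene-1,2-dione), via hydroxycyclobutenone 3 (not isolated)
Conditions: LiAlH(OtBu)3, THF, −20 °C; then 2 M HCl, CH2Cl2, rt
Reagents that add atoms: water, O
Why: The bulky hydride stops after 1,2-reduction of one carbonyl group, and acid then ionises the carbinol of 3 to an allyloxy-stabilised cyclobutenyl cation that takes up water at the remote allyloxy carbon and loses allyl alcohol, which is the established reduction–hydrolysis route from dialkyl squarates to alkyl semisquarates.

Step 3
Reactants: 5 3-bromofuran; 4 allyl semisquarate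
Product: 7 rac-3-(allyloxy)-4-(furan-3-yl)-4-hydroxycyclobut-2-en-1-one, via 3-lithiofuran 6 (not isolated)
Conditions: 5, n-BuLi, THF, −78 °C; cannulation into 4, THF, −78 °C; AcOH, −78 °C
Reagents that add atoms: none
Why: Bromine–lithium exchange gives 3-lithiofuran, positionally stable at −78 °C, which adds 1,2 to the ketone-like carbonyl beside the allyloxy-bearing carbon and not to the vinylogous ester carbonyl (standard organolithium addition to cyclobutenediones); the furan stands in for the butenolide because a 4-metallated 5-alkoxybutenolide would expel its ring carboxylate anti-periplanar to the carbon–metal bond and give an allene, and the racemic carbinol centre is erased in step 6.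

Step 4
Reactants: 7 rac-3-(allyloxy)-4-(furan-3-yl)-4-hydroxycyclobut-2-en-1-one
Product: 9 4-[2-(allyloxy)-1-hydroxy-4-oxocyclobut-2-en-1-yl]-5-hydroxyfuran-2(5H)-one (diastereomer mixture), via furan endoperoxide 8 (not isolated)
Conditions: O2, tetraphenylporphyrin (cat.), i-Pr2NEt, CH2Cl2, −78 °C, visible light
Reagents that add atoms: oxygen, O=O
Why: Singlet oxygen adds [4+2] to the furan far faster than to the electron-poor cyclobutenone alkene or the terminal allyl alkene, and the hindered amine removes the bridgehead proton of 8 that lies away from the bulky carbinol substituent (Kornblum–DeLaMare fragmentation, the known regioselective photooxygenation of 3-substituted furans), so the lactone carbonyl forms at the far carbon and the lactol carbon beside the substituent, as both lactol epimers.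

Step 5
Reactants: 9 4-[2-(allyloxy)-1-hydroxy-4-oxocyclobut-2-en-1-yl]-5-hydroxyfuran-2(5H)-one; 10 (S)-1-phenylethanol
Product: 11 4-[2-(allyloxy)-1-hydroxy-4-oxocyclobut-2-en-1-yl]-5-[(1S)-1-phenylethoxy]furan-2(5H)-one (both carbinol epimers and both C5 epimers; auxiliary carbon S)
Conditions: CSA (5 mol %), 4 Å molecular sieves, CH2Cl2, rt
Reagents that add atoms: none
Why: Acid-catalysed pseudo-ester (acetal) formation of a γ-hydroxybutenolide runs at room temperature and so spares the heat-sensitive ring and the vinylogous ester; C5 forms without control as both epimers, which the S auxiliary turns into diastereomers that are sorted after step 6, when the carbinol centre no longer multiplies the isomers.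

Step 6
Reactants: 11 4-[2-(allyloxy)-1-hydroxy-4-oxocyclobut-2-en-1-yl]-5-[(1S)-1-phenylethoxy]furan-2(5H)-one
Product: 14 (3S)-5-(allyloxy)-4,7-dihydroxy-3-[(1S)-1-phenylethoxy]isobenzofuran-1(3H)-one, via dienylketene 12 (not isolated), via cyclohexadienone 13 (not isolated)
Conditions: toluene (0.02 M, degassed), 110 °C, Ar; then SiO2 chromatography (separation of the C3 epimers)
Reagents that add atoms: none
Why: Heating cleaves the C1–C4 bond of the cyclobutenone in a conrotatory 4π opening to dienylketene 12, whose ketene carbon bonds to butenolide C3 (the carbon α to the lactone carbonyl) in a disrotatory 6π electrocyclisation to cyclohexadienone 13, and enolisation of the doubly activated ring-fusion hydrogen gives hydroquinone 14. The closest known reaction type is the Moore-type thermal ring expansion of 4-alkenyl-4-hydroxycyclobutenones to hydroquinones, here with a butenolide as the alkenyl group. Ring B is the only ring closed, a six-membered carbocycle made by 6π electrocyclisation from the four cyclobutenone carbons and C4=C3 of the butenolide, while ring D is carried in intact. No stereocentre is created: the carbinol carbon becomes sp2 carbon C4, so both carbinol epimers converge, and the acetal carbon is a spectator under these neutral conditions, so only two C3 epimers remain, which are diastereomers through the S auxiliary and are separated by chromatography (3S taken on, assignment to be secured by X-ray analysis, the other epimer re-equilibrated with CSA and recycled). The step needs torquoselectivity, and the substrate secures it because the donor hydroxyl rotates outward and the acceptor-substituted alkenyl group inward, which puts the butenolide alkene beside the ketene and keeps the hydroxyl from lactonising onto it. Regiochemistry is fixed by the connectivity of 11 (ketene carbon to C7–OH beside the lactone carbonyl, CH to C6, allyloxy carbon to C5, carbinol carbon to C4–OH beside the acetal carbon), and dilution and exclusion of air guard against intermolecular ketene capture and quinone formation.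

Step 7
Reactants: 14 (3S)-5-(allyloxy)-4,7-dihydroxy-3-[(1S)-1-phenylethoxy]isobenzofuran-1(3H)-one
Product: 15 (3S)-5-(allyloxy)-6-formyl-4,7-dihydroxy-3-[(1S)-1-phenylethoxy]isobenzofuran-1(3H)-one
Conditions: MgCl2, Et3N, (CH2O)n, THF, 65 °C, Ar; cold aq. citric acid
Reagents that add atoms: paraformaldehyde (as formaldehyde), C=O
Why: In this Casnati–Skattebøl ortho-formylation the magnesium phenoxide of the C7 hydroxyl delivers formaldehyde to C6, the only free ring position and one activated by two ortho oxygens, and a second formaldehyde oxidises the benzylic alkoxide to the aldehyde under mildly basic conditions that leave acetal, lactone and allyl ether alone.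

Step 8
Reactants: 16 3-fluoro-5-methylphenol
Product: 17 4-bromo-3-fluoro-5-methylphenol
Conditions: NBS, MeCN, 0 °C
Reagents that add atoms: N-bromosuccinimide, O=C1CCC(=O)N1Br
Why: Electrophilic aromatic bromination with NBS in acetonitrile goes para to a phenol hydroxyl, and that carbon is further activated by the ortho fluorine and ortho methyl groups, which puts the halogen where the ring A carboxyl carbon is needed.

Step 9
Reactants: 17 4-bromo-3-fluoro-5-methylphenol
Product: 18 5-(benzyloxy)-2-bromo-1-fluoro-3-methylbenzene
Conditions: BnBr, K2CO3, DMF, rt
Reagents that add atoms: benzyl bromide, BrCc1ccccc1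
Why: This Williamson ether synthesis masks the ring A phenol, whose free phenoxide would switch off the later SNAr, with a group that leaves in the final hydrogenolysis.

Step 10
Reactants: 18 5-(benzyloxy)-2-bromo-1-fluoro-3-methylbenzene
Product: 20 6-(benzyloxy)-3-bromo-2-fluoro-4-methylbenzaldehyde, via aryllithium 19 (not isolated)
Conditions: LiN(i-Pr)2, THF, −78 °C; DMF, −78 °C; AcOH
Reagents that add atoms: N,N-dimethylformamide, CN(C)C=O
Why: In this directed ortho-metalation and DMF formylation the hydrogen between fluorine and benzyloxy is the only strongly acidified one, the amide base does not exchange the bromine, no more stable anion exists to drive a halogen dance, and at −78 °C aryllithium 19 does not lose LiF.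

Step 11
Reactants: 20 6-(benzyloxy)-3-bromo-2-fluoro-4-methylbenzaldehyde
Product: 21 1-(benzyloxy)-4-bromo-2-(dimethoxymethyl)-3-fluoro-5-methylbenzene
Conditions: HC(OMe)3, p-TsOH·H2O (cat.), MeOH, rt
Reagents that add atoms: trimethyl orthoformate, COC(OC)OC
Why: Acid-catalysed acetalisation with the orthoformate as water scavenger masks the aldehyde for the organolithium step.

Step 12
Reactants: 21 1-(benzyloxy)-4-bromo-2-(dimethoxymethyl)-3-fluoro-5-methylbenzene
Product: 24 allyl 4-(benzyloxy)-2-fluoro-3-formyl-6-methylbenzoate, via aryllithium 22 (not isolated), via acetal ester 23 (not isolated)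
Conditions: n-BuLi, THF, −78 °C; ClCO2CH2CH=CH2, −78 to 0 °C; then 1 M HCl, THF, rt
Reagents that add atoms: allyl chloroformate, C=CCOC(=O)Cl; water, O
Why: Bromine–lithium exchange outruns any attack on acetal or benzyl ether, aryllithium 22 is acylated only once because the doubly ortho-substituted ester is shielded, and dilute acid then hydrolyses only the dimethyl acetal; the formyl group was installed before the ester because a base would otherwise deprotonate the methyl group ortho to the ester (lateral metalation).

Step 13
Reactants: 15 (3S)-5-(allyloxy)-6-formyl-4,7-dihydroxy-3-[(1S)-1-phenylethoxy]isobenzofuran-1(3H)-one; 24 allyl 4-(benzyloxy)-2-fluoro-3-formyl-6-methylbenzoate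
Product: 25 allyl 2-{[(3S)-5-(allyloxy)-6-formyl-7-hydroxy-1-oxo-3-[(1S)-1-phenylethoxy]-1,3-dihydroisobenzofuran-4-yl]oxy}-4-(benzyloxy)-3-formyl-6-methylbenzoate
Conditions: Cs2CO3 (2.5 equiv), DMF (dry, degassed), rt to 50 °C
Reagents that add atoms: none
Why: In this nucleophilic aromatic substitution (addition–elimination) the fluoride of 24 is activated by an ortho formyl and an ortho ester group, and in the dianion of 15 the C4 phenoxide, conjugated with neither carbonyl group, is far more nucleophilic than the C7 phenoxide, which is delocalised into both the formyl and the lactone carbonyl, so the ether should form at C4 only, while carbonate is too weak to deprotonate the acetal carbon of the electron-rich anion and C3 keeps its configuration.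

Step 14
Reactants: 25 diaryl ether bis-allyl compound
Product: 26 4-(benzyloxy)-3-formyl-2-{[(3S)-6-formyl-5,7-dihydroxy-1-oxo-3-[(1S)-1-phenylethoxy]-1,3-dihydroisobenzofuran-4-yl]oxy}-6-methylbenzoic acid
Conditions: Pd(PPh3)4 (5 mol %), PhNHMe, THF, rt; pH 5 citrate wash
Reagents that add atoms: none
Why: In this Tsuji–Trost deallylation zerovalent palladium ionises both the allyl ester and the allyl aryl ether (a formyl-stabilised phenoxide is a good leaving group) to π-allyl complexes that N-methylaniline captures, under neutral conditions that leave acetal, benzyl ether and aldehydes untouched, since a secondary aniline cannot form an imine.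

Step 15
Reactants: 26 seco acid
Product: 27 (1S)-10-(benzyloxy)-4-hydroxy-8-methyl-3,7-dioxo-1-[(1S)-1-phenylethoxy]-1,3-dihydro-7H-isobenzofuro[4,5-b][1,4]benzodioxepine-5,11-dicarbaldehyde
Conditions: DCC, DMAP (cat.), CH2Cl2 (high dilution, slow addition), 0 °C to rt
Reagents that add atoms: none
Why: This is the carbodiimide (Steglich-type) lactonisation used for depsidones; only the hydroxyl ortho to the ether oxygen can reach the activated carboxyl and close seven-membered ring C, because the other phenol is para to the ether oxygen and held in hydrogen bonds to two carbonyl groups, and dilution suppresses intermolecular acylation.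

Step 16
Reactants: 27 protected depsidone
Product: 28 (1S)-1,4,10-trihydroxy-8-methyl-3,7-dioxo-1,3-dihydro-7H-isobenzofuro[4,5-b][1,4]benzodioxepine-5,11-dicarbaldehyde (target)
Conditions: H2 (1 atm), 10% Pd/C, EtOAc–THF, rt, stopped at full conversion; filtration and evaporation below rt
Reagents that add atoms: none
Why: Catalytic hydrogenolysis cleaves the O–CH2Ph and O–CH(CH3)Ph bonds on their benzylic side, so no bond at C1 is broken and the S configuration is retained, while the hydrogen-bonded aromatic aldehydes are reduced more slowly, as is known for benzyl-protected formyl depsides.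

Compound list
1 | squaric acid | O=C1C(O)=C(O)C1=O | starting material
2 | diallyl squarate | C=CCOC1=C(OCC=C)C(=O)C1=O | intermediate
3 | 2,3-bis(allyloxy)-4-hydroxycyclobut-2-en-1-one (racemic, not isolated) | C=CCOC1=C(OCC=C)C(O)C1=O | intermediate
4 | 3-(allyloxy)cyclobut-3-ene-1,2-dione (allyl semisquarate) | O=C1C=C(OCC=C)C1=O | intermediate
5 | 3-bromofuran | Brc1ccoc1 | starting material
6 | 3-lithiofuran (not isolated) | [Li]c1ccoc1 | intermediate
7 | rac-3-(allyloxy)-4-(furan-3-yl)-4-hydroxycyclobut-2-en-1-one | O=C1C=C(OCC=C)C1(O)c1ccoc1 | intermediate
8 | furan endoperoxide of 7 (2,3,7-trioxabicyclo[2.2.1]hept-5-ene, not isolated) | O=C1C=C(OCC=C)C1(O)C1=CC2OOC1O2 | intermediate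
9 | 4-[2-(allyloxy)-1-hydroxy-4-oxocyclobut-2-en-1-yl]-5-hydroxyfuran-2(5H)-one (diastereomer mixture) | O=C1C=C(OCC=C)C1(O)C1=CC(=O)OC1O | intermediate
10 | (S)-1-phenylethanol | C[C@H](O)c1ccccc1 | starting material
11 | 4-[2-(allyloxy)-1-hydroxy-4-oxocyclobut-2-en-1-yl]-5-[(1S)-1-phenylethoxy]furan-2(5H)-one (carbinol carbon and C5 as both epimers, auxiliary S) | O=C1C=C(OCC=C)C1(O)C1=CC(=O)OC1O[C@@H](C)c1ccccc1 | intermediate
12 | dienylketene, butenolide cis to the ketenyl carbon (not isolated) | O=C=C/C(OCC=C)=C(/O)C1=CC(=O)OC1O[C@@H](C)c1ccccc1 | intermediate
13 | cyclohexadienone from 6π closure (not isolated) | O=C1C=C(OCC=C)C(O)=C2C1C(=O)OC2O[C@@H](C)c1ccccc1 | intermediate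
14 | (3S)-5-(allyloxy)-4,7-dihydroxy-3-[(1S)-1-phenylethoxy]isobenzofuran-1(3H)-one | C=CCOc1cc(O)c2c(c1O)[C@@H](O[C@@H](C)c1ccccc1)OC2=O | intermediate
15 | (3S)-5-(allyloxy)-6-formyl-4,7-dihydroxy-3-[(1S)-1-phenylethoxy]isobenzofuran-1(3H)-one | C=CCOc1c(C=O)c(O)c2c(c1O)[C@@H](O[C@@H](C)c1ccccc1)OC2=O | intermediate
16 | 3-fluoro-5-methylphenol | Cc1cc(O)cc(F)c1 | starting material
17 | 4-bromo-3-fluoro-5-methylphenol | Cc1cc(O)cc(F)c1Br | intermediate
18 | 5-(benzyloxy)-2-bromo-1-fluoro-3-methylbenzene | Cc1cc(OCc2ccccc2)cc(F)c1Br | intermediate
19 | 2-(benzyloxy)-5-bromo-6-fluoro-4-methylphenyllithium (not isolated) | Cc1cc(OCc2ccccc2)c([Li])c(F)c1Br | intermediate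
20 | 6-(benzyloxy)-3-bromo-2-fluoro-4-methylbenzaldehyde | Cc1cc(OCc2ccccc2)c(C=O)c(F)c1Br | intermediate
21 | 1-(benzyloxy)-4-bromo-2-(dimethoxymethyl)-3-fluoro-5-methylbenzene | Cc1cc(OCc2ccccc2)c(C(OC)OC)c(F)c1Br | intermediate
22 | 4-(benzyloxy)-3-(dimethoxymethyl)-2-fluoro-6-methylphenyllithium (not isolated) | Cc1cc(OCc2ccccc2)c(C(OC)OC)c(F)c1[Li] | intermediate
23 | allyl 4-(benzyloxy)-3-(dimethoxymethyl)-2-fluoro-6-methylbenzoate (not isolated) | Cc1cc(OCc2ccccc2)c(C(OC)OC)c(F)c1C(=O)OCC=C | intermediate
24 | allyl 4-(benzyloxy)-2-fluoro-3-formyl-6-methylbenzoate | Cc1cc(OCc2ccccc2)c(C=O)c(F)c1C(=O)OCC=C | intermediate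
25 | diaryl ether bis-allyl compound (name in step 13) | C=CCOc1c(C=O)c(O)c2c(c1Oc1c(C=O)c(OCc3ccccc3)cc(C)c1C(=O)OCC=C)[C@@H](O[C@@H](C)c1ccccc1)OC2=O | intermediate
26 | seco acid (name in step 14) | Oc1c(C=O)c(O)c2c(c1Oc1c(C=O)c(OCc3ccccc3)cc(C)c1C(=O)O)[C@@H](O[C@@H](C)c1ccccc1)OC2=O | intermediate
27 | protected depsidone (name in step 15) | Cc1cc(OCc4ccccc4)c(C=O)c2c1C(=O)Oc1c(C=O)c(O)c3c(c1O2)[C@@H](O[C@@H](C)c1ccccc1)OC3=O | intermediate
28 | (1S)-1,4,10-trihydroxy-8-methyl-3,7-dioxo-1,3-dihydro-7H-isobenzofuro[4,5-b][1,4]benzodioxepine-5,11-dicarbaldehyde | Cc1cc(O)c(C=O)c2c1C(=O)Oc1c(C=O)c(O)c3c(c1O2)[C@@H](O)OC3=O | target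

Total step count: 16. Longest linear sequence: 11 steps (steps 1–7 and 13–16, from squaric acid); the ring A branch (steps 8–12) joins at step 13.

Steps most likely to fail

1. Step 6 (key step).
- Risk: closure onto the electron-poor, trisubstituted butenolide alkene may be slow. The ketene is then consumed by hydroxyl groups, either by inward rotation of the carbinol hydroxyl followed by lactonisation or by intermolecular ester formation. A [3,3] shift of the allyloxy group may set in on prolonged heating.
- Fallback: it sets out from 11 and comes back at 14. N-(trimethylsilyl)imidazole in CH2Cl2 at rt turns 11 into the carbinol trimethylsilyl ether F1, in which no hydroxyl is left to attack the ketene and the silyloxy group still rotates outward. Thermolysis in toluene gives the 4-O-silyl hydroquinone F2. Et3N·3HF in THF at 0 °C followed by chromatographic separation of the C3 epimers gives 14.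

2. Step 13.
- Risk: both partners carry two ortho substituents, so addition to the ipso carbon may be too slow. Attack of the phenoxide on the allyl ester or on a formyl carbon, or oxidative loss of the dianion, may then take over.
- Fallback: it sets out from 15 and 20 and comes back at 27, bringing in the carboxyl carbon only after the ether bond.
- Ether bond: 15 and bromo aldehyde 20, whose fluorine has a compact, non-electrophilic bromine beside it, are coupled with Cs2CO3 in DMSO at 80 °C to give the bromo diaryl ether F3.
- Deallylation: Pd(PPh3)4 and N-methylaniline in THF at rt remove the allyl ether to give the bromophenol F4, the hindered aryl bromide staying inert at rt.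
- Ring closure: palladium-catalysed carbonylative lactonisation (Pd(OAc)2, Xantphos, CO 1 atm, Et3N, toluene, 90 °C) closes ring C to 27, which is the known intramolecular aryloxycarbonylation of aryl halides.

3. Step 16.
- Risk: slow cleavage of the hindered secondary benzylic ether may let hydrogenation of the formyl groups or hydrogenolysis of the benzylic C1–O bonds catch up. The freed lactol may also epimerise by ring opening on the catalyst support.
- Fallback: it sets out from 27 and ends directly at 28. BCl3 with pentamethylbenzene as cation scavenger in CH2Cl2 at −78 °C, quenched cold with pH 7 phosphate buffer, is used. This Lewis-acid dealkylation breaks both benzylic O–C bonds on the carbocation side, touches no aldehyde and breaks no bond at C1.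

Further compounds
F1 | step 6 | 4-[2-(allyloxy)-4-oxo-1-(trimethylsilyloxy)cyclobut-2-en-1-yl]-5-[(1S)-1-phenylethoxy]furan-2(5H)-one (epimer mixture as 11) | O=C1C=C(OCC=C)C1(O[Si](C)(C)C)C1=CC(=O)OC1O[C@@H](C)c1ccccc1
F2 | step 6 | 5-(allyloxy)-7-hydroxy-3-[(1S)-1-phenylethoxy]-4-(trimethylsilyloxy)isobenzofuran-1(3H)-one (both C3 epimers) | C=CCOc1cc(O)c2c(c1O[Si](C)(C)C)C(O[C@@H](C)c1ccccc1)OC2=O
F3 | step 13 | (3S)-5-(allyloxy)-4-[3-(benzyloxy)-6-bromo-2-formyl-5-methylphenoxy]-6-formyl-7-hydroxy-3-[(1S)-1-phenylethoxy]isobenzofuran-1(3H)-one | C=CCOc1c(C=O)c(O)c2c(c1Oc1c(C=O)c(OCc3ccccc3)cc(C)c1Br)[C@@H](O[C@@H](C)c1ccccc1)OC2=O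
F4 | step 13 | (3S)-4-[3-(benzyloxy)-6-bromo-2-formyl-5-methylphenoxy]-6-formyl-5,7-dihydroxy-3-[(1S)-1-phenylethoxy]isobenzofuran-1(3H)-one | Oc1c(C=O)c(O)c2c(c1Oc1c(C=O)c(OCc3ccccc3)cc(C)c1Br)[C@@H](O[C@@H](C)c1ccccc1)OC2=O
F0 | step 16 | none | none
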